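Locants used throughout: ring C1 (C=O), C2=C3, C4 (C–OMe), C5 (CH2), C6 (quaternary carbon); side chain C8 (CH–CH3) and C7 (benzylic carbon).

**Plan**
1. Retrosynthesis first cuts the acetyl C–O bond at C7 and the C7–H bond (megaphone 14, then aryl ketone 13), then the O–CH3 bond and, by inversion, the C4–O bond.
2. The central cut is C6–C8. The ring C1=O and the C7 oxygen stand 1,4 to each other across this bond, so at the ketone level it is the middle bond of a 1,4-diketone and C6 and C8 are both enolate carbons (like polarity).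
3. The bond is therefore made by oxidative coupling of the two enol ethers held on one i-Pr2Si bridge, a temporary tether that leaves in the same step. The last cuts are allyl–C6 and the C4 carbinol of ketal 1.
4. Forward: the six-membered ring is carried through from 1 and no ring is built. The pieces are joined in the order allyl (step 4), aryl propanone unit 6 (steps 5 and 6), then C4 inversion and methylation, C7 reduction and acetylation.
5. Stereochemistry: C4 comes from asymmetric transfer hydrogenation (S), serves as the control element on the face opposite the incoming side chain, and is then inverted to R by a Mitsunobu reaction. C6 and C8 are set in the key step, and C7 by catalyst-controlled hydrogenation.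

Key step: step 6

Remark: 1 and 6 are taken as purchasable. Compound 5 is drawn as the expected trans isomer, although its C6 configuration is erased again in step 5.

**Route**

Step 1
Reactants: 1 1,4-dioxaspiro[4.5]dec-6-en-8-one
Product: 2 (8S)-1,4-dioxaspiro[4.5]dec-6-en-8-ol
Conditions: RuCl[(S,S)-TsDPEN](p-cymene) (cat.), HCO2Na, Bu4NCl (cat.), CH2Cl2/H2O, 30 °C
Reagents that add atoms: none
Why: Noyori asymmetric transfer hydrogenation: the Ru–H/N–H catalyst reduces the enone carbonyl in 1,2-fashion with the alkenyl group in the role usually played by an aryl group, which should set the carbinol carbon (later C4) as S.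

Step 2
Reactants: 2 (8S)-1,4-dioxaspiro[4.5]dec-6-en-8-ol
Product: 3 (8S)-8-[(tert-butyldimethylsilyl)oxy]-1,4-dioxaspiro[4.5]dec-6-ene
Conditions: TBSCl, imidazole, DMF, rt
Reagents that add atoms: tert-butyldimethylsilyl chloride, CC(C)(C)[Si](C)(C)Cl
Why: Imidazole-promoted silyl ether formation at the secondary allylic alcohol; the stereocentre is not touched.

Step 3
Reactants: 3 (8S)-8-[(tert-butyldimethylsilyl)oxy]-1,4-dioxaspiro[4.5]dec-6-ene
Product: 4 (4S)-4-[(tert-butyldimethylsilyl)oxy]cyclohex-2-en-1-one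
Conditions: PPTS (cat.), acetone/H2O, 50 °C
Reagents that add atoms: water, O
Why: Acid-catalysed hydrolysis of the allylic dioxolane (ketal cleavage) unmasks the enone carbonyl, the later C1, while the mild acid should leave the TBS ether intact.

Step 4
Reactants: 4 (4S)-4-[(tert-butyldimethylsilyl)oxy]cyclohex-2-en-1-one
Product: 5 (4S,6S)-4-[(tert-butyldimethylsilyl)oxy]-6-(prop-2-en-1-yl)cyclohex-2-en-1-one (trans)
Conditions: LDA, THF, −78 °C; allyl bromide, DMPU, −78 → −30 °C
Reagents that add atoms: allyl bromide, C=CCBr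
Why: Kinetic deprotonation at C6 gives the cross-conjugated lithium dienolate, which is C-allylated (enolate alkylation) anti to the C4 silyloxy group to give mainly the trans isomer; this centre becomes planar again in step 5.

Step 5
Reactants: 5 (4S,6S)-4-[(tert-butyldimethylsilyl)oxy]-6-(prop-2-en-1-yl)cyclohex-2-en-1-one; 6 1-(3,4,5-trimethoxyphenyl)propan-1-one
Product: 8 {[(4S)-4-[(tert-butyldimethylsilyl)oxy]-2-(prop-2-en-1-yl)cyclohexa-1,5-dien-1-yl]oxy}{[(1Z)-1-(3,4,5-trimethoxyphenyl)prop-1-en-1-yl]oxy}di(propan-2-yl)silane, via chlorosilyl dienol ether 7 (not isolated)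
Conditions: (i) 5, LDA, THF, −78 °C; i-Pr2SiCl2 (excess), −78 °C → rt, then volatiles off; (ii) Li enolate of 6 (LiHMDS, THF, −78 °C), −78 °C → rt
Reagents that add atoms: dichlorodi(propan-2-yl)silane, CC(C)[Si](Cl)(Cl)C(C)C
Why: Stepwise O-silylation of two lithium enolates by one dichlorosilane (silyl enol ether formation): the dienolate of 5 replaces the first chloride and, after removal of the excess silane, the Z enolate of 6 (geometry from amide-base deprotonation of the aryl ethyl ketone) replaces the second, so the unsymmetrical bis-enol ether should form without homo-products.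

Step 6
Reactants: 8 {[(4S)-4-[(tert-butyldimethylsilyl)oxy]-2-(prop-2-en-1-yl)cyclohexa-1,5-dien-1-yl]oxy}{[(1Z)-1-(3,4,5-trimethoxyphenyl)prop-1-en-1-yl]oxy}di(propan-2-yl)silane
Product: 9 (4S,6R)-4-[(tert-butyldimethylsilyl)oxy]-6-[(2S)-1-oxo-1-(3,4,5-trimethoxyphenyl)propan-2-yl]-6-(prop-2-en-1-yl)cyclohex-2-en-1-one
Conditions: (NH4)2Ce(NO3)6 (2.2 equiv), NaHCO3, MeCN/EtCN, −20 °C
Reagents that add atoms: none
Why: One-electron oxidation of the electron-rich tetrasubstituted silyl dienol ether by Ce(IV) gives a radical cation whose C6 is attacked by C8 of the tethered aryl enol ether, and a second oxidation with loss of the diisopropylsilyl bridge releases the ring C1 and the aryl C7 carbonyl groups. The closest known reaction type is the oxidative cross-coupling of unsymmetrical silyl bis-enol ethers to 1,4-diketones with quaternary centres, an oxidative union of two enolate carbons of like polarity. No ring of the target is closed; the only ring formed is the transient seven-membered 1,3-dioxa-2-silacycle (7-endo attack within the O–Si–O tether), which collapses again when silicon leaves. C6 should be set by attack on the dienol ether face anti to the C4 silyloxy group, and C8 by the Z geometry of the aryl enol ether together with the stacked, staggered arrangement that the short O–Si–O bridge enforces, in which the C8 methyl lies anti to the allyl group. The step needs cross- instead of homo-coupling and bond formation at C6 and C8 only; the tether makes the coupling intramolecular, the fully substituted dienol ether is the most easily oxidised site, and NaHCO3 and low temperature should spare the TBS ether, the allyl group and the trimethoxyarene.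

Step 7
Reactants: 9 (4S,6R)-4-[(tert-butyldimethylsilyl)oxy]-6-[(2S)-1-oxo-1-(3,4,5-trimethoxyphenyl)propan-2-yl]-6-(prop-2-en-1-yl)cyclohex-2-en-1-one
Product: 10 (4S,6R)-4-hydroxy-6-[(2S)-1-oxo-1-(3,4,5-trimethoxyphenyl)propan-2-yl]-6-(prop-2-en-1-yl)cyclohex-2-en-1-one
Conditions: HF·pyridine, pyridine, THF, 0 °C → rt
Reagents that add atoms: none
Why: Fluoride-induced cleavage of the silyl ether driven by the Si–F bond (desilylation) under buffered, non-basic conditions, which should leave the base-sensitive C8 centre next to the aryl ketone untouched.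

Step 8
Reactants: 10 (4S,6R)-4-hydroxy-6-[(2S)-1-oxo-1-(3,4,5-trimethoxyphenyl)propan-2-yl]-6-(prop-2-en-1-yl)cyclohex-2-en-1-one
Product: 11 (4R,6R)-4-[(4-nitrobenzoyl)oxy]-6-[(2S)-1-oxo-1-(3,4,5-trimethoxyphenyl)propan-2-yl]-6-(prop-2-en-1-yl)cyclohex-2-en-1-one
Conditions: 4-O2NC6H4CO2H, PPh3, DIAD, THF, 0 °C → rt
Reagents that add atoms: 4-nitrobenzoic acid, OC(=O)c1ccc(cc1)[N+](=O)[O-]
Why: Mitsunobu reaction: the C4 alkoxyphosphonium ion is displaced by 4-nitrobenzoate in an SN2 step, which inverts C4 from S to R and places the oxygen cis to the side chain as in the target.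

Step 9
Reactants: 11 (4R,6R)-4-[(4-nitrobenzoyl)oxy]-6-[(2S)-1-oxo-1-(3,4,5-trimethoxyphenyl)propan-2-yl]-6-(prop-2-en-1-yl)cyclohex-2-en-1-one
Product: 12 (4R,6R)-4-hydroxy-6-[(2S)-1-oxo-1-(3,4,5-trimethoxyphenyl)propan-2-yl]-6-(prop-2-en-1-yl)cyclohex-2-en-1-one
Conditions: K2CO3 (cat.), MeOH, 0 °C
Reagents that add atoms: none
Why: Base-catalysed transesterification (methanolysis) of the activated aryl ester at the acyl carbon; the C4–O bond is not broken, so the R configuration is kept.

Step 10
Reactants: 12 (4R,6R)-4-hydroxy-6-[(2S)-1-oxo-1-(3,4,5-trimethoxyphenyl)propan-2-yl]-6-(prop-2-en-1-yl)cyclohex-2-en-1-one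
Product: 13 (4R,6R)-4-methoxy-6-[(2S)-1-oxo-1-(3,4,5-trimethoxyphenyl)propan-2-yl]-6-(prop-2-en-1-yl)cyclohex-2-en-1-one
Conditions: MeOTf, 2,6-di-tert-butyl-4-methylpyridine, CH2Cl2, 0 °C → rt
Reagents that add atoms: methyl trifluoromethanesulfonate, COS(=O)(=O)C(F)(F)F
Why: O-Methylation of the secondary allylic alcohol with a hard methylating agent and a hindered pyridine base (Williamson-type alkylation without an alkoxide), which retains C4 and avoids enolisation at C8.

Step 11
Reactants: 13 (4R,6R)-4-methoxy-6-[(2S)-1-oxo-1-(3,4,5-trimethoxyphenyl)propan-2-yl]-6-(prop-2-en-1-yl)cyclohex-2-en-1-one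
Product: 14 megaphone, (4R,6R)-6-[(1R,2S)-1-hydroxy-1-(3,4,5-trimethoxyphenyl)propan-2-yl]-4-methoxy-6-(prop-2-en-1-yl)cyclohex-2-en-1-one
Conditions: trans-RuH(η1-BH4)[(S)-xylbinap][(S,S)-dpen] (cat.), H2 (8 atm), i-PrOH, 25 °C, no added base
Reagents that add atoms: none
Why: Noyori asymmetric hydrogenation by an outer-sphere Ru–H/N–H mechanism: the catalyst enantiomer that gives (R)-1-arylalkanols should deliver hydride to one face of the aryl ketone and set C7 as R (OH syn to the C8 methyl, against the intrinsic 1,2-induction of the C8 centre), while the alkenes and the ring ketone, flanked by the quaternary C6, should not react.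

Step 12
Reactants: 14 megaphone
Product: 15 megaphone acetate, (1R,2S)-2-[(1R,5R)-5-methoxy-2-oxo-1-(prop-2-en-1-yl)cyclohex-3-en-1-yl]-1-(3,4,5-trimethoxyphenyl)propyl acetate
Conditions: Ac2O, pyridine, DMAP (cat.), CH2Cl2, rt
Reagents that add atoms: acetic anhydride, CC(=O)OC(C)=O
Why: DMAP-catalysed acylation of the secondary benzylic alcohol (nucleophilic catalysis); no stereocentre is involved.

**Compound list**

1 | 1,4-dioxaspiro[4.5]dec-6-en-8-one | O=C1C=CC2(OCCO2)CC1 | starting material
2 | (8S)-1,4-dioxaspiro[4.5]dec-6-en-8-ol | O[C@@H]1C=CC2(OCCO2)CC1 | intermediate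
3 | (8S)-8-[(tert-butyldimethylsilyl)oxy]-1,4-dioxaspiro[4.5]dec-6-ene | CC(C)(C)[Si](C)(C)O[C@@H]1C=CC2(OCCO2)CC1 | intermediate
4 | (4S)-4-[(tert-butyldimethylsilyl)oxy]cyclohex-2-en-1-one | O=C1C=C[C@@H](O[Si](C)(C)C(C)(C)C)CC1 | intermediate
5 | (4S,6S)-4-[(tert-butyldimethylsilyl)oxy]-6-(prop-2-en-1-yl)cyclohex-2-en-1-one | C=CC[C@H]1C[C@H](O[Si](C)(C)C(C)(C)C)C=CC1=O | intermediate
6 | 1-(3,4,5-trimethoxyphenyl)propan-1-one | CCC(=O)c1cc(OC)c(OC)c(OC)c1 | starting material
7 | chloro{[(4S)-4-[(tert-butyldimethylsilyl)oxy]-2-(prop-2-en-1-yl)cyclohexa-1,5-dien-1-yl]oxy}di(propan-2-yl)silane | C=CCC1=C(O[Si](Cl)(C(C)C)C(C)C)C=C[C@@H](O[Si](C)(C)C(C)(C)C)C1 | intermediate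
8 | {[(4S)-4-[(tert-butyldimethylsilyl)oxy]-2-(prop-2-en-1-yl)cyclohexa-1,5-dien-1-yl]oxy}{[(1Z)-1-(3,4,5-trimethoxyphenyl)prop-1-en-1-yl]oxy}di(propan-2-yl)silane | C=CCC1=C(O[Si](C(C)C)(C(C)C)O/C(=C\C)c2cc(OC)c(OC)c(OC)c2)C=C[C@@H](O[Si](C)(C)C(C)(C)C)C1 | intermediate
9 | (4S,6R)-4-[(tert-butyldimethylsilyl)oxy]-6-[(2S)-1-oxo-1-(3,4,5-trimethoxyphenyl)propan-2-yl]-6-(prop-2-en-1-yl)cyclohex-2-en-1-one | C=CC[C@]1([C@H](C)C(=O)c2cc(OC)c(OC)c(OC)c2)C[C@H](O[Si](C)(C)C(C)(C)C)C=CC1=O | intermediate
10 | (4S,6R)-4-hydroxy-6-[(2S)-1-oxo-1-(3,4,5-trimethoxyphenyl)propan-2-yl]-6-(prop-2-en-1-yl)cyclohex-2-en-1-one | C=CC[C@]1([C@H](C)C(=O)c2cc(OC)c(OC)c(OC)c2)C[C@H](O)C=CC1=O | intermediate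
11 | (4R,6R)-4-[(4-nitrobenzoyl)oxy]-6-[(2S)-1-oxo-1-(3,4,5-trimethoxyphenyl)propan-2-yl]-6-(prop-2-en-1-yl)cyclohex-2-en-1-one | C=CC[C@]1([C@H](C)C(=O)c2cc(OC)c(OC)c(OC)c2)C[C@@H](OC(=O)c2ccc(cc2)[N+](=O)[O-])C=CC1=O | intermediate
12 | (4R,6R)-4-hydroxy-6-[(2S)-1-oxo-1-(3,4,5-trimethoxyphenyl)propan-2-yl]-6-(prop-2-en-1-yl)cyclohex-2-en-1-one | C=CC[C@]1([C@H](C)C(=O)c2cc(OC)c(OC)c(OC)c2)C[C@@H](O)C=CC1=O | intermediate
13 | (4R,6R)-4-methoxy-6-[(2S)-1-oxo-1-(3,4,5-trimethoxyphenyl)propan-2-yl]-6-(prop-2-en-1-yl)cyclohex-2-en-1-one | C=CC[C@]1([C@H](C)C(=O)c2cc(OC)c(OC)c(OC)c2)C[C@@H](OC)C=CC1=O | intermediate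
14 | megaphone, (4R,6R)-6-[(1R,2S)-1-hydroxy-1-(3,4,5-trimethoxyphenyl)propan-2-yl]-4-methoxy-6-(prop-2-en-1-yl)cyclohex-2-en-1-one | C=CC[C@]1([C@H](C)[C@@H](O)c2cc(OC)c(OC)c(OC)c2)C[C@@H](OC)C=CC1=O | intermediate
15 | megaphone acetate, (1R,2S)-2-[(1R,5R)-5-methoxy-2-oxo-1-(prop-2-en-1-yl)cyclohex-3-en-1-yl]-1-(3,4,5-trimethoxyphenyl)propyl acetate | C=CC[C@]1([C@H](C)[C@@H](OC(C)=O)c2cc(OC)c(OC)c(OC)c2)C[C@@H](OC)C=CC1=O | target

**Step count and risks**

Total step count: 12. Longest linear sequence: 12 steps (1 to 15); 6 is purchased and enters in step 5.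

The three steps most likely to fail are steps 6, 11 and 8.

First, step 6. The tethered coupling may show poor facial selectivity at C6 or the wrong sense at C8, and the hindered radical cation may lose silicon and be protonated before the carbon–carbon bond forms. The same bond would then be made without the tether, setting out from 5. An intermolecular oxidative heterocoupling of two lithium enolates, the dienolate of 5 and the Z enolate of (R)-4-benzyl-3-propanoyl-1,3-oxazolidin-2-one (LDA, THF, −78 °C, then Fe(acac)3), would let the auxiliary instead of the tether fix C8 and would give the N-acyloxazolidinone adduct F1. Exchange of the auxiliary with lithium ethanethiolate would give the S-ethyl thioester F2. A Liebeskind–Srogl coupling of F2 with (3,4,5-trimethoxyphenyl)boronic acid (Pd2(dba)3, tri(2-furyl)phosphine, copper(I) thiophene-2-carboxylate) would install the aryl ketone and come back to the route at 9.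

Second, step 11. The catalyst has to override the intrinsic 1,2-induction of the C8 centre (mismatched double stereodifferentiation), and turnover at the hindered aryl ketone may stall, so that conversion stays incomplete or the C7 selectivity erodes. Setting out from 13, the ketone would instead be hydrogenated with the enantiomeric (R)/(R,R) catalyst in the matched sense to 7-epi-megaphone F3. The benzylic alcohol would then be inverted and acetylated in one operation by a Mitsunobu reaction with acetic acid (PPh3, DIAD), which comes back to the route at 15.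

Third, step 8. SN2′ attack at C2 or elimination towards the cross-conjugated dienone may compete with direct displacement at the allylic C4 on the ring face that carries the side chain. Setting out from 10, inversion would be replaced by an oxidation–reduction sequence. Dess–Martin oxidation would give the ene-dione F4, and Luche reduction (NaBH4, CeCl3, MeOH, −78 °C) at the unhindered C4 carbonyl should deliver hydride from the ring face of the smaller allyl group, away from the branched side chain. This places the hydroxyl cis to the side chain and comes back to the route at 12.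

**Further compounds**

F1 | step 6 | (4R)-4-benzyl-3-{(2S)-2-[(1R,5S)-5-[(tert-butyldimethylsilyl)oxy]-2-oxo-1-(prop-2-en-1-yl)cyclohex-3-en-1-yl]propanoyl}-1,3-oxazolidin-2-one | C=CC[C@]1([C@H](C)C(=O)N2[C@H](Cc3ccccc3)COC2=O)C[C@H](O[Si](C)(C)C(C)(C)C)C=CC1=O
F2 | step 6 | S-ethyl (2S)-2-[(1R,5S)-5-[(tert-butyldimethylsilyl)oxy]-2-oxo-1-(prop-2-en-1-yl)cyclohex-3-en-1-yl]propanethioate | C=CC[C@]1([C@H](C)C(=O)SCC)C[C@H](O[Si](C)(C)C(C)(C)C)C=CC1=O
F3 | step 11 | 7-epi-megaphone, (4R,6R)-6-[(1S,2S)-1-hydroxy-1-(3,4,5-trimethoxyphenyl)propan-2-yl]-4-methoxy-6-(prop-2-en-1-yl)cyclohex-2-en-1-one | C=CC[C@]1([C@H](C)[C@H](O)c2cc(OC)c(OC)c(OC)c2)C[C@@H](OC)C=CC1=O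
F4 | step 8 | (5R)-5-[(2S)-1-oxo-1-(3,4,5-trimethoxyphenyl)propan-2-yl]-5-(prop-2-en-1-yl)cyclohex-2-ene-1,4-dione | C=CC[C@]1([C@H](C)C(=O)c2cc(OC)c(OC)c(OC)c2)CC(=O)C=CC1=O
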